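In the 3.0 s this flask runs, the coupling partner passes through 2.99 of its own half-lives of 1.0 s, so we reckon by counting time against that clock.

solid substrate 1.0 mM; coupling partner 2.00 mM; time 3.0 s

- how much target and solid product together there is at 3.0 s, in percent of the solid substrate charged
- concentration of dissolved substrate in solution at 3.0 s, in percent of saturation

    solid product ⇌ target, rate k1*(cs1 - [target]) while solid is left; crystals form when [target] > cs1 (cs1 = 0.33 mM, k1 = 61 s⁻¹)
    coupling partner → side product (k2 = 0.69 s⁻¹)
    2 solid substrate → homo dimer (k3 = 660 M⁻¹ s⁻¹)
    solid substrate ⇌ dissolved substrate, rate k4*(cs4 - [dissolved substrate]) while solid is left; crystals form when [dissolved substrate] > cs4 (cs4 = 0.53 mM, k4 = 0.85 s⁻¹)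
    dissolved substrate + coupling partner → target (k5 = 220 M⁻¹ s⁻¹)

The partner's decay constant 0.69 s⁻¹ is larger than the 0.117 s⁻¹ that coupling can take from it even at saturation, so we let the partner fall by its own step. Dissolved substrate then couples in a pseudo-first-order way with a fading constant, and we carry the coupling exposure, the number of coupling lifetimes that a dissolved substrate sees up to a given time, the integral of rate constant times partner: 0.557 by the end of the run. Target is the exposure times the partner-weighted mean of dissolved substrate. With that mean at saturation, target could reach 0.295 mM, which is less than its solubility of 0.33 mM, so crystals play no part.

Dissolved substrate starts from nothing and climbs with rate constant 0.85 s⁻¹. Taking its value at one partner half-life gives 0.304 mM and so 17.0% of the charge. The weak link is that single point, so we weight the whole climb by the partner instead, which gives 14.5%, and we commit to that number. That climb counts no drain of dissolved substrate by coupling, whose constant at the charged partner is 0.440 s⁻¹, half of the climbing constant, so we take the number as leaning high. For saturation we can state a ceiling of 92.2%.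

The forecast says 12%, lower than our yield, and 78%, on the ground that “The solid substrate is lost fast to homodimerisation”.

The flask gives 12.2% and 79.6%. With the coupling partner charged at 1.13 mM instead, the yield has moved by 5 points. Dividing this flask's target by the exposure reads a partner-weighted mean dissolved substrate of 0.220 mM. The neighbour flask charged with 0.60 mM of solid substrate has the same partner charge and time, hence the same exposure, and that mean carried over gives 20.4% of its charge; it holds 19.4%.

The constants were chosen freely; the result is computed.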